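**Plan**

- Numbering (germacrane): ten-membered ring C1(=CH)–C2(OAc)–C3H2–C4(OH)(CH3)–C5H2–C6(O-methacryloyl)–C7–C8–C9(=CH)–C10(CH3); butenolide ring O–C12(=O)–C11(C13H2OH)=C7–C8. TBS = tert-butyldimethylsilyl.
- Retrosynthesis, in order: C13–O silyl ether; the C8=C9 alkylidene butenolide back to a 2,3,4-trisubstituted furan (ring O, C8, C7, C11, C12); the C6 ester and carbinol back to a C6 ketone; the carbocycle opened at C4–C5; then C2–C3 (allyl), C6–C7 (acyl), C9–alkyne carbon and the furan ring itself.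
- Enabling feature: C6(O)–C5H2–C4(OH) is an aldol retron across C4–C5. The furan holds the C6 chloroacetyl group (on C7) and the C9 chain (on C8) on neighbouring ring atoms, so a samarium enolate at C5 lies within reach of the C4 methyl ketone. Helpers: Cl on C5, the furan as latent butenolide, TBS on C13–O; they leave in steps 14, 17–18 and 19.
- Forward order: furan ring (steps 1–6), side chain and C2 (7–13), ten-membered ring (14), C6 (15–16), butenolide ring from the furan (17–18), deprotection (19).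
- Stereochemistry: C2 from (S)-BINOL/Ti(OiPr)4-catalysed allylation; C4 from C2 in the ring closure (1,3-anti); C6 from C4 by hydroxyl-directed 1,3-anti reduction; C1=C10 (E) from the allylic oxidation of prenyl acetate; C8=C9 geometry from the ring.

Key step: step 14

**Route**

Step 1
Reactants: 1 2,2-dimethyl-1,3-dioxan-5-one; 2 ethynylmagnesium bromide
Product: 3 5-ethynyl-2,2-dimethyl-1,3-dioxan-5-ol
Conditions: 2 (0.5 M in THF, 1.2 equiv), THF, 0 °C; aq. NH4Cl
Reagents that add atoms: none
Why: Grignard addition of the acetylide to the symmetric ketone gives the tertiary propargylic alcohol, and no stereocentre arises because the two ring CH2O arms are identical.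

Step 2
Reactants: 4 3-methylbut-2-en-1-yl acetate (prenyl acetate)
Product: 5 (2E)-4-hydroxy-3-methylbut-2-en-1-yl acetate
Conditions: SeO2 (0.2 equiv), t-BuOOH (70% aq., 3 equiv), salicylic acid (0.1 equiv), CH2Cl2, 23 °C
Reagents that add atoms: tert-butyl hydroperoxide CC(C)(C)OO
Why: Riley allylic oxidation (ene reaction of SeO2, then [2,3]-sigmatropic shift, t-BuOOH as terminal oxidant) hydroxylates the methyl group trans to the CH2OAc chain, which fixes the E geometry of the later C1=C10 bond.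

Step 3
Reactants: 5 (2E)-4-hydroxy-3-methylbut-2-en-1-yl acetate
Product: 6 (2E)-4-bromo-3-methylbut-2-en-1-yl acetate
Conditions: CBr4 (1.2 equiv), PPh3 (1.25 equiv), CH2Cl2, 0 °C
Reagents that add atoms: carbon tetrabromide BrC(Br)(Br)Br
Why: Appel bromination converts the primary allylic alcohol to the bromide at 0 °C without allylic transposition or loss of alkene geometry.

Step 4
Reactants: 3 5-ethynyl-2,2-dimethyl-1,3-dioxan-5-ol; 6 (2E)-4-bromo-3-methylbut-2-en-1-yl acetate
Product: 7 (2E)-6-(5-hydroxy-2,2-dimethyl-1,3-dioxan-5-yl)-3-methylhex-2-en-5-yn-1-yl acetate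
Conditions: CuI (1.0 equiv), NaI (1.0 equiv), K2CO3 (1.5 equiv), DMF, 23 °C
Reagents that add atoms: none
Why: The copper acetylide displaces the primary allylic halide at the unhindered CH2 (SN2, E geometry retained), a standard copper-mediated alkyne–allyl halide coupling that tolerates the free tertiary hydroxyl and the acetate.

Step 5
Reactants: 7 (2E)-6-(5-hydroxy-2,2-dimethyl-1,3-dioxan-5-yl)-3-methylhex-2-en-5-yn-1-yl acetate
Product: 8 (2E)-7,8-dihydroxy-7-(hydroxymethyl)-3-methyloct-2-en-5-yn-1-yl acetate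
Conditions: AcOH/H2O (4:1), 40 °C
Reagents that add atoms: none
Why: Acid-catalysed ketal hydrolysis frees the two primary hydroxyls, while the acetate and the skipped enyne are stable to warm aqueous acetic acid.

Step 6
Reactants: 8 (2E)-7,8-dihydroxy-7-(hydroxymethyl)-3-methyloct-2-en-5-yn-1-yl acetate
Product: 9 (2E)-4-[4-(hydroxymethyl)-3-iodofuran-2-yl]-3-methylbut-2-en-1-yl acetate
Conditions: I2 (3 equiv), NaHCO3 (3 equiv), MeCN, 0 to 23 °C
Reagents that add atoms: iodine II
Why: Electrophilic 5-endo-dig iodocyclisation of the 3-alkyne-1,2-diol (a primary hydroxyl attacks the iodonium-activated alkyne at the future C8) followed by loss of water aromatises to the 3-iodofuran; the two hydroxymethyl groups are equivalent, so one regioisomer forms and the spare one becomes C13–OH.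

Step 7
Reactants: 9 (2E)-4-[4-(hydroxymethyl)-3-iodofuran-2-yl]-3-methylbut-2-en-1-yl acetate
Product: 10 (2E)-4-[4-(TBS-oxymethyl)-3-iodofuran-2-yl]-3-methylbut-2-en-1-yl acetate
Conditions: TBSCl (1.2 equiv), imidazole (2 equiv), DMF, 0 °C
Reagents that add atoms: tert-butyldimethylsilyl chloride CC(C)(C)[Si](C)(C)Cl
Why: Imidazole-promoted silylation protects the only free (primary) hydroxyl so that it cannot quench the later Grignard and samarium enolate steps.

Step 8
Reactants: 10 (2E)-4-[4-(TBS-oxymethyl)-3-iodofuran-2-yl]-3-methylbut-2-en-1-yl acetate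
Product: 11 (2E)-4-[4-(TBS-oxymethyl)-3-iodofuran-2-yl]-3-methylbut-2-en-1-ol
Conditions: K2CO3 (0.2 equiv), MeOH, 0 °C
Reagents that add atoms: none
Why: Base-catalysed transesterification with methanol removes the primary allylic acetate, while the silyl ether and the iodofuran are inert.

Step 9
Reactants: 11 (2E)-4-[4-(TBS-oxymethyl)-3-iodofuran-2-yl]-3-methylbut-2-en-1-ol; 12 2-chloro-N-methoxy-N-methylacetamide
Product: 14 1-{4-(TBS-oxymethyl)-2-[(2E)-4-hydroxy-2-methylbut-2-en-1-yl]furan-3-yl}-2-chloroethan-1-one, via furylmagnesium chloride 13 (not isolated)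
Conditions: iPrMgCl·LiCl (2.2 equiv), THF, −20 °C; then 12 (1.5 equiv), −20 to 0 °C; aq. NH4Cl
Reagents that add atoms: none
Why: After deprotonation of the hydroxyl, iodine–magnesium exchange gives the 3-furylmagnesium species (magnesium counter-ion and low temperature disfavour O-to-C silyl migration), which is acylated once by the amide (Weinreb ketone synthesis, the chelated tetrahedral adduct prevents over-addition) to place the chloroacetyl group on C7.

Step 10
Reactants: 14 1-{4-(TBS-oxymethyl)-2-[(2E)-4-hydroxy-2-methylbut-2-en-1-yl]furan-3-yl}-2-chloroethan-1-one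
Product: 15 (2E)-4-[4-(TBS-oxymethyl)-3-(chloroacetyl)furan-2-yl]-3-methylbut-2-enal
Conditions: MnO2 (20 equiv), CH2Cl2, 23 °C
Reagents that add atoms: none
Why: MnO2 oxidises the allylic alcohol selectively to the E enal, and the α-chloro ketone and silyl ether do not react.

Step 11
Reactants: 15 (2E)-4-[4-(TBS-oxymethyl)-3-(chloroacetyl)furan-2-yl]-3-methylbut-2-enal; 16 allyltributylstannane
Product: 17 1-{4-(TBS-oxymethyl)-2-[(2E,4S)-4-hydroxy-2-methylhepta-2,6-dien-1-yl]furan-3-yl}-2-chloroethan-1-one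
Conditions: (S)-BINOL (0.2 equiv), Ti(OiPr)4 (0.1 equiv), 4 Å molecular sieves, 16 (1.5 equiv), CH2Cl2, −20 °C; aq. NaHCO3
Reagents that add atoms: none
Why: Keck asymmetric allylation: the (S)-BINOL–titanium Lewis acid activates the aldehyde (far more reactive than the hindered furyl ketone) and directs allyl transfer from tin to its Si face, which sets C2 as S.

Step 12
Reactants: 17 1-{4-(TBS-oxymethyl)-2-[(2E,4S)-4-hydroxy-2-methylhepta-2,6-dien-1-yl]furan-3-yl}-2-chloroethan-1-one
Product: 18 (2E,4S)-1-[4-(TBS-oxymethyl)-3-(chloroacetyl)furan-2-yl]-2-methylhepta-2,6-dien-4-yl acetate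
Conditions: Ac2O (1.5 equiv), pyridine (3 equiv), DMAP (0.05 equiv), CH2Cl2, 0 °C
Reagents that add atoms: acetic anhydride CC(=O)OC(C)=O
Why: DMAP-catalysed acetylation of the secondary allylic alcohol installs the C2 acetate of the target with retention of configuration.

Step 13
Reactants: 18 (2E,4S)-1-[4-(TBS-oxymethyl)-3-(chloroacetyl)furan-2-yl]-2-methylhepta-2,6-dien-4-yl acetate
Product: 19 (2E,4S)-1-[4-(TBS-oxymethyl)-3-(chloroacetyl)furan-2-yl]-2-methyl-6-oxohept-2-en-4-yl acetate
Conditions: PdCl2 (0.1 equiv), CuCl (1.0 equiv), O2 (1 atm), DMF/H2O (7:1), 23 °C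
Reagents that add atoms: water O
Why: Tsuji–Wacker oxidation: Markovnikov hydroxypalladation of the only monosubstituted alkene gives the C4 methyl ketone, the trisubstituted alkene and the furan reacting much more slowly.

Step 14
Reactants: 19 (2E,4S)-1-[4-(TBS-oxymethyl)-3-(chloroacetyl)furan-2-yl]-2-methyl-6-oxohept-2-en-4-yl acetate
Product: 22 (6S,8S,9E)-3-(TBS-oxymethyl)-6-hydroxy-6,10-dimethyl-4-oxo-4,5,6,7,8,11-hexahydrocyclodeca[b]furan-8-yl acetate, via samarium enolate 20 (not isolated), via samarium aldolate 21 (not isolated)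
Conditions: SmI2 (2.2 equiv, 0.1 M in THF), slow addition of 19 (final 2 mM), THF, −78 °C; sat. aq. NH4Cl at −78 °C
Reagents that add atoms: none
Why: Two single-electron transfers from SmI2 to the chloroacetyl group of 19 expel chloride and give the O-bound trivalent samarium enolate 20 with its nucleophilic carbon fixed at C5; this adds to the C4 methyl ketone through a closed, samarium-bridged six-membered chair transition state to give the chelated aldolate 21, which is protonated cold to 22. The closest known reaction type is the SmI2-promoted intramolecular Reformatsky-type aldol of α-halo carbonyl compounds, which closes six-membered rings onto ketones with 1,3-induction and medium and large rings onto aldehydes. The ten-membered carbocycle closes in a 10-(enolexo)-exo-trig mode. The new C4 stereocentre is controlled by the resident C2 acetoxy centre: with the E C1=C10 bond and the furan limiting the chain to one low-strain loop, the ketone face is attacked with the C2–O and C4=O dipoles opposed (1,3-anti model), so C4–OH should end up anti to C2–OAc. The step needs chemoselectivity (the α-chloro furyl ketone is reduced far faster at −78 °C than the dialkyl ketone, the allylic acetate or the furan), a single enolate regioisomer (fixed by the position of the halogen; no base is present, so no E1cB loss of the C2 acetate) and ring closure over oligomerisation (slow addition to high dilution, and the two arms sit on adjacent furan carbons C7 and C8). The chelated tertiary aldolate is kept at −78 °C until the quench to suppress retro-aldol opening.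

Step 15
Reactants: 22 (6S,8S,9E)-3-(TBS-oxymethyl)-6-hydroxy-6,10-dimethyl-4-oxo-4,5,6,7,8,11-hexahydrocyclodeca[b]furan-8-yl acetate
Product: 23 (4R,6R,8S,9E)-3-(TBS-oxymethyl)-4,6-dihydroxy-6,10-dimethyl-4,5,6,7,8,11-hexahydrocyclodeca[b]furan-8-yl acetate
Conditions: Me4NBH(OAc)3 (5 equiv), MeCN/AcOH (1:1), −30 °C; aq. NaHCO3
Reagents that add atoms: none
Why: Evans–Saksena reduction: the C4 hydroxyl exchanges onto boron and hydride is delivered intramolecularly through a chair transition state to the acid-activated C6 ketone, which gives the 1,3-anti diol (C6 R; the descriptor at C4 changes by priority only).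

Step 16
Reactants: 23 (4R,6R,8S,9E)-3-(TBS-oxymethyl)-4,6-dihydroxy-6,10-dimethyl-4,5,6,7,8,11-hexahydrocyclodeca[b]furan-8-yl acetate
Product: 24 (4R,6S,8S,9E)-8-(acetyloxy)-3-(TBS-oxymethyl)-6-hydroxy-6,10-dimethyl-4,5,6,7,8,11-hexahydrocyclodeca[b]furan-4-yl 2-methylprop-2-enoate
Conditions: methacrylic anhydride (1.5 equiv), Et3N (3 equiv), DMAP (0.1 equiv), CH2Cl2, 0 to 23 °C
Reagents that add atoms: methacrylic anhydride C=C(C)C(=O)OC(=O)C(C)=C
Why: DMAP-catalysed acylation is selective for the secondary C6 hydroxyl over the tertiary C4 hydroxyl on steric grounds and retains the C6 configuration.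

Step 17
Reactants: 24 (4R,6S,8S,9E)-8-(acetyloxy)-3-(TBS-oxymethyl)-6-hydroxy-6,10-dimethyl-4,5,6,7,8,11-hexahydrocyclodeca[b]furan-4-yl 2-methylprop-2-enoate
Product: 26 (4R,6S,8S,9E)-8-(acetyloxy)-3-(TBS-oxymethyl)-6,11a-dihydroxy-6,10-dimethyl-2-oxo-2,4,5,6,7,8,11,11a-octahydrocyclodeca[b]furan-4-yl 2-methylprop-2-enoate (C8 hemiketal, both epimers), via furan endoperoxide 25 (not isolated)
Conditions: O2, visible light, tetraphenylporphyrin (1 mol%), iPr2NEt (0.5 equiv), CH2Cl2, −78 °C
Reagents that add atoms: dioxygen O=O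
Why: Singlet oxygen adds [4+2] across C8 and C12 of the electron-rich furan (faster than the ene reaction of the acetate-deactivated C1=C10 alkene), and base-induced Kornblum–DeLaMare cleavage at the only bridgehead C–H (C12) gives the C12 lactone carbonyl and the C8 hemiketal, whose epimers converge in the next step.

Step 18
Reactants: 26 C8 hemiketal butenolide (as named in step 17)
Product: 28 (4R,6S,8S,9E,11E)-8-(acetyloxy)-3-(TBS-oxymethyl)-6-hydroxy-6,10-dimethyl-2-oxo-2,4,5,6,7,8-hexahydrocyclodeca[b]furan-4-yl 2-methylprop-2-enoate, via hemiketal mesylate 27 (not isolated)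
Conditions: MsCl (1.2 equiv), Et3N (3 equiv), CH2Cl2, −40 to 0 °C
Reagents that add atoms: none
Why: The acidic pseudo-acid hydroxyl at C8 (in equilibrium with the ring-opened keto carboxylate) should be sulfonylated in preference to the tertiary C4 alcohol, and elimination of methanesulfonate towards the allylic C9–H, the only β-hydrogens (dehydration by E1/E2 elimination), gives the conjugated alkylidene butenolide; the ten-membered ring with its E C1=C10 bond is expected to hold C10 cis to C7 on the new C8=C9 bond.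

Step 19
Reactants: 28 TBS ether of the target (as named in step 18)
Product: 29 CNP0246543.2, (4R,6S,8S,9E,11E)-8-(acetyloxy)-6-hydroxy-3-(hydroxymethyl)-6,10-dimethyl-2-oxo-2,4,5,6,7,8-hexahydrocyclodeca[b]furan-4-yl 2-methylprop-2-enoate
Conditions: HF·pyridine, pyridine, THF, 0 to 23 °C
Reagents that add atoms: none
Why: Buffered fluoride cleavage of the primary silyl ether should leave the acetate, the methacrylate, the tertiary alcohol and the alkylidene butenolide untouched.

**Compound list**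

1 | 2,2-dimethyl-1,3-dioxan-5-one | CC1(C)OCC(=O)CO1 | starting material
2 | ethynylmagnesium bromide | C#C[Mg]Br | starting material
3 | 5-ethynyl-2,2-dimethyl-1,3-dioxan-5-ol | CC1(C)OCC(O)(C#C)CO1 | intermediate
4 | 3-methylbut-2-en-1-yl acetate (prenyl acetate) | CC(C)=CCOC(C)=O | starting material
5 | (2E)-4-hydroxy-3-methylbut-2-en-1-yl acetate | CC(=O)OC/C=C(C)/CO | intermediate
6 | (2E)-4-bromo-3-methylbut-2-en-1-yl acetate | CC(=O)OC/C=C(C)/CBr | intermediate
7 | (2E)-6-(5-hydroxy-2,2-dimethyl-1,3-dioxan-5-yl)-3-methylhex-2-en-5-yn-1-yl acetate | CC(=O)OC/C=C(C)/CC#CC1(O)COC(C)(C)OC1 | intermediate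
8 | (2E)-7,8-dihydroxy-7-(hydroxymethyl)-3-methyloct-2-en-5-yn-1-yl acetate | CC(=O)OC/C=C(C)/CC#CC(O)(CO)CO | intermediate
9 | (2E)-4-[4-(hydroxymethyl)-3-iodofuran-2-yl]-3-methylbut-2-en-1-yl acetate | CC(=O)OC/C=C(C)/Cc1occ(CO)c1I | intermediate
10 | (2E)-4-[4-(TBS-oxymethyl)-3-iodofuran-2-yl]-3-methylbut-2-en-1-yl acetate | CC(=O)OC/C=C(C)/Cc1occ(CO[Si](C)(C)C(C)(C)C)c1I | intermediate
11 | (2E)-4-[4-(TBS-oxymethyl)-3-iodofuran-2-yl]-3-methylbut-2-en-1-ol | OC/C=C(C)/Cc1occ(CO[Si](C)(C)C(C)(C)C)c1I | intermediate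
12 | 2-chloro-N-methoxy-N-methylacetamide | CON(C)C(=O)CCl | starting material
13 | chloromagnesium alkoxide of the 3-furylmagnesium chloride from 11 (not isolated) | Cl[Mg]OC/C=C(C)/Cc1occ(CO[Si](C)(C)C(C)(C)C)c1[Mg]Cl | intermediate
14 | 1-{4-(TBS-oxymethyl)-2-[(2E)-4-hydroxy-2-methylbut-2-en-1-yl]furan-3-yl}-2-chloroethan-1-one | OC/C=C(C)/Cc1occ(CO[Si](C)(C)C(C)(C)C)c1C(=O)CCl | intermediate
15 | (2E)-4-[4-(TBS-oxymethyl)-3-(chloroacetyl)furan-2-yl]-3-methylbut-2-enal | O=C/C=C(C)/Cc1occ(CO[Si](C)(C)C(C)(C)C)c1C(=O)CCl | intermediate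
16 | allyltributylstannane | C=CC[Sn](CCCC)(CCCC)CCCC | starting material
17 | 1-{4-(TBS-oxymethyl)-2-[(2E,4S)-4-hydroxy-2-methylhepta-2,6-dien-1-yl]furan-3-yl}-2-chloroethan-1-one | C=CC[C@H](O)/C=C(C)/Cc1occ(CO[Si](C)(C)C(C)(C)C)c1C(=O)CCl | intermediate
18 | (2E,4S)-1-[4-(TBS-oxymethyl)-3-(chloroacetyl)furan-2-yl]-2-methylhepta-2,6-dien-4-yl acetate | C=CC[C@H](OC(C)=O)/C=C(C)/Cc1occ(CO[Si](C)(C)C(C)(C)C)c1C(=O)CCl | intermediate
19 | (2E,4S)-1-[4-(TBS-oxymethyl)-3-(chloroacetyl)furan-2-yl]-2-methyl-6-oxohept-2-en-4-yl acetate | CC(=O)C[C@H](OC(C)=O)/C=C(C)/Cc1occ(CO[Si](C)(C)C(C)(C)C)c1C(=O)CCl | intermediate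
20 | trivalent samarium enolate of 19 at C5=C6 (not isolated) | CC(=O)C[C@H](OC(C)=O)/C=C(C)/Cc1occ(CO[Si](C)(C)C(C)(C)C)c1C(=C)O[Sm](I)I | intermediate
21 | trivalent samarium C4 aldolate of 22 (not isolated) | O=C1C[C@@](C)(O[Sm](I)I)C[C@H](OC(C)=O)/C=C(C)/Cc2occ(CO[Si](C)(C)C(C)(C)C)c21 | intermediate
22 | (6S,8S,9E)-3-(TBS-oxymethyl)-6-hydroxy-6,10-dimethyl-4-oxo-4,5,6,7,8,11-hexahydrocyclodeca[b]furan-8-yl acetate | O=C1C[C@@](C)(O)C[C@H](OC(C)=O)/C=C(C)/Cc2occ(CO[Si](C)(C)C(C)(C)C)c21 | intermediate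
23 | (4R,6R,8S,9E)-3-(TBS-oxymethyl)-4,6-dihydroxy-6,10-dimethyl-4,5,6,7,8,11-hexahydrocyclodeca[b]furan-8-yl acetate | O[C@@H]1C[C@@](C)(O)C[C@H](OC(C)=O)/C=C(C)/Cc2occ(CO[Si](C)(C)C(C)(C)C)c21 | intermediate
24 | (4R,6S,8S,9E)-8-(acetyloxy)-3-(TBS-oxymethyl)-6-hydroxy-6,10-dimethyl-4,5,6,7,8,11-hexahydrocyclodeca[b]furan-4-yl 2-methylprop-2-enoate | C=C(C)C(=O)O[C@@H]1C[C@@](C)(O)C[C@H](OC(C)=O)/C=C(C)/Cc2occ(CO[Si](C)(C)C(C)(C)C)c21 | intermediate
25 | C8,C12-endoperoxide of the furan of 24 (not isolated) | C=C(C)C(=O)O[C@@H]1C[C@@](C)(O)C[C@H](OC(C)=O)/C=C(C)/CC23OOC(O2)C(CO[Si](C)(C)C(C)(C)C)=C13 | intermediate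
26 | (4R,6S,8S,9E)-8-(acetyloxy)-3-(TBS-oxymethyl)-6,11a-dihydroxy-6,10-dimethyl-2-oxo-2,4,5,6,7,8,11,11a-octahydrocyclodeca[b]furan-4-yl 2-methylprop-2-enoate (11a epimers) | C=C(C)C(=O)O[C@@H]1C[C@@](C)(O)C[C@H](OC(C)=O)/C=C(C)/CC2(O)OC(=O)C(CO[Si](C)(C)C(C)(C)C)=C12 | intermediate
27 | 11a-O-methanesulfonate of 26 (not isolated) | C=C(C)C(=O)O[C@@H]1C[C@@](C)(O)C[C@H](OC(C)=O)/C=C(C)/CC2(OS(C)(=O)=O)OC(=O)C(CO[Si](C)(C)C(C)(C)C)=C12 | intermediate
28 | (4R,6S,8S,9E,11E)-8-(acetyloxy)-3-(TBS-oxymethyl)-6-hydroxy-6,10-dimethyl-2-oxo-2,4,5,6,7,8-hexahydrocyclodeca[b]furan-4-yl 2-methylprop-2-enoate | C=C(C)C(=O)O[C@@H]1C[C@@](C)(O)C[C@H](OC(C)=O)/C=C(C)/C=C2/OC(=O)C(CO[Si](C)(C)C(C)(C)C)=C21 | intermediate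
29 | CNP0246543.2, (4R,6S,8S,9E,11E)-8-(acetyloxy)-6-hydroxy-3-(hydroxymethyl)-6,10-dimethyl-2-oxo-2,4,5,6,7,8-hexahydrocyclodeca[b]furan-4-yl 2-methylprop-2-enoate | C=C(C)C(=O)O[C@@H]1C[C@@](C)(O)C[C@H](OC(C)=O)/C=C(C)/C=C2/OC(=O)C(CO)=C21 | target

**Step count and risks**

Total steps: 19. Longest linear sequence: 18 steps (4 to 29, steps 2–19).

Steps most likely to fail:

Step 14. The samarium enolate may be quenched by proton transfer from the α-hydrogens of the C4 ketone, the strained tertiary aldolate may reopen by retro-aldol before the quench, or the facial bias at C4 may be weak. The fallback changes the ring closure from a reductively generated, chelated metal enolate to a Lewis acid-promoted addition of an isolated enol silane. Setting out from 19, reductive silylation (Zn, TMSCl, MeCN, 0 °C) gives the trimethylsilyl enol ether of the C6 ketone F1 with the C4 ketone untouched. An intramolecular Mukaiyama aldol (TiCl4, CH2Cl2, −78 °C, high dilution) then closes C4–C5 through an open transition state, in which the Lewis acid activates the ketone and silyl transfer makes the addition irreversible. Aqueous work-up returns the route at 22.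

Step 18. Sulfonylation or ionisation may engage the free tertiary C4 hydroxyl, leading to elimination there or to transannular capture of the C8 cation as a C4–O–C8 bridged ketal. The fallback masks that hydroxyl first. Setting out from 24, silylation (TESOTf, 2,6-lutidine, CH2Cl2, −78 °C) gives the C4 triethylsilyl ether F2. Photo-oxygenation as in step 17 passes through the endoperoxide F3 to the hemiketal butenolide F4. MsCl/Et3N, which can now be used in excess, passes through the hemiketal mesylate F5 to the bis-silylated alkylidene butenolide F6. HF·pyridine removes both silyl ethers and returns the route at 29.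

Step 15. Slow exchange of the hindered tertiary hydroxyl onto boron may let non-directed hydride delivery compete, so that the ring conformation rather than the C4 hydroxyl decides the face and the 1,3-anti selectivity is eroded. The fallback aims for the opposite diastereomer and then inverts. Setting out from 22, chelation-controlled reduction (Zn(BH4)2, Et2O, −20 °C) gives the 1,3-syn diol, the C6 epimer of 23, F7. Mitsunobu esterification with methacrylic acid (PPh3, diisopropyl azodicarboxylate, toluene, 0 °C) inverts C6 while installing the ester and returns the route at 24.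

**Further compounds**

F1 | step 14 | (2E,4S)-1-[4-(TBS-oxymethyl)-3-{1-[(trimethylsilyl)oxy]ethenyl}furan-2-yl]-2-methyl-6-oxohept-2-en-4-yl acetate | CC(=O)C[C@H](OC(C)=O)/C=C(C)/Cc1occ(CO[Si](C)(C)C(C)(C)C)c1C(=C)O[Si](C)(C)C
F2 | step 18 | (4R,6S,8S,9E)-8-(acetyloxy)-3-(TBS-oxymethyl)-6,10-dimethyl-6-[(triethylsilyl)oxy]-4,5,6,7,8,11-hexahydrocyclodeca[b]furan-4-yl 2-methylprop-2-enoate | C=C(C)C(=O)O[C@@H]1C[C@@](C)(O[Si](CC)(CC)CC)C[C@H](OC(C)=O)/C=C(C)/Cc2occ(CO[Si](C)(C)C(C)(C)C)c21
F3 | step 18 | C8,C12-endoperoxide of the furan of F2 (not isolated) | C=C(C)C(=O)O[C@@H]1C[C@@](C)(O[Si](CC)(CC)CC)C[C@H](OC(C)=O)/C=C(C)/CC23OOC(O2)C(CO[Si](C)(C)C(C)(C)C)=C13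
F4 | step 18 | C4 triethylsilyl ether of 26 (11a epimers) | C=C(C)C(=O)O[C@@H]1C[C@@](C)(O[Si](CC)(CC)CC)C[C@H](OC(C)=O)/C=C(C)/CC2(O)OC(=O)C(CO[Si](C)(C)C(C)(C)C)=C12
F5 | step 18 | 11a-O-methanesulfonate of F4 (not isolated) | C=C(C)C(=O)O[C@@H]1C[C@@](C)(O[Si](CC)(CC)CC)C[C@H](OC(C)=O)/C=C(C)/CC2(OS(C)(=O)=O)OC(=O)C(CO[Si](C)(C)C(C)(C)C)=C12
F6 | step 18 | C4 triethylsilyl ether of 28 | C=C(C)C(=O)O[C@@H]1C[C@@](C)(O[Si](CC)(CC)CC)C[C@H](OC(C)=O)/C=C(C)/C=C2/OC(=O)C(CO[Si](C)(C)C(C)(C)C)=C21
F7 | step 15 | (4S,6R,8S,9E)-3-(TBS-oxymethyl)-4,6-dihydroxy-6,10-dimethyl-4,5,6,7,8,11-hexahydrocyclodeca[b]furan-8-yl acetate | O[C@H]1C[C@@](C)(O)C[C@H](OC(C)=O)/C=C(C)/Cc2occ(CO[Si](C)(C)C(C)(C)C)c21
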